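**Plan**

- Retrosynthesis: the ester C–O bond is cut last. Before that the benzene ring is taken apart: H2 is added back (phenol to a racemic 4-substituted cyclohex-2-enone), then the ring C1–C6 single bond and the C2=C3 double bond are cut (C1 carries the CH2CH2O arm, C4 is the carbonyl/phenol carbon).
- Enabling feature: in the benzene ring the hydroxyl carbon C4 lies para to C1, the carbon bearing the CH2CH2O arm. This 1,4-pattern is the aromatised form of a 4-substituted cyclohex-2-enone. C1, C2 and the arm come from the α-carbon, formyl carbon and chain of 4-oxobutyl hexacosanoate; C3–C6 and the oxygen come from methyl vinyl ketone.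
- Forward: the chain is joined first (monoesterification of butane-1,4-diol, then oxidation to the aldehyde), the six-membered carbocycle is closed in one operation, and dehydrogenation makes it aromatic.
- Stereochemistry: the target has no stereogenic element. The one stereocentre that appears on the way (C1 of the enone) is formed as a racemate and is erased on aromatisation.

Key step: step 3

Remark: because the target is achiral, "single enantiomer" can only mean the one constitution shown, so no asymmetric step is planned.

**Route**

Step 1
Reactants: 1 hexacosanoic acid; 2 butane-1,4-diol (5 equiv)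
Product: 3 4-hydroxybutyl hexacosanoate
Conditions: DCC (1.1 equiv), DMAP (0.1 equiv), THF/CH2Cl2, 40 °C
Reagents that add atoms: none
Why: Steglich esterification, in which the five-fold excess of the symmetrical diol should make monoacylation dominant; surplus diol is washed out with water and the urea is filtered off.

Step 2
Reactants: 3 4-hydroxybutyl hexacosanoate
Product: 4 4-oxobutyl hexacosanoate
Conditions: TEMPO (0.1 equiv), PhI(OAc)2 (1.1 equiv), CH2Cl2, rt
Reagents that add atoms: none
Why: oxoammonium-mediated (TEMPO/diacetoxyiodobenzene) oxidation of a primary alcohol should stop cleanly at the aldehyde under anhydrous conditions and leaves the saturated ester untouched.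

Step 3
Reactants: 4 4-oxobutyl hexacosanoate; 5 methyl vinyl ketone (1.5 equiv)
Product: 9 racemic 2-(4-oxocyclohex-2-en-1-yl)ethyl hexacosanoate, via enamine 6 (not isolated), via keto aldehyde 7 (not isolated), via aldol 8 (not isolated)
Conditions: Et2NH (0.3 equiv), toluene, 45 °C; then strip volatiles, TsOH·H2O (0.2 equiv), toluene, 90 °C (Dean–Stark)
Reagents that add atoms: none
Why: Diethylamine condenses with the unbranched aldehyde 4 to enamine 6, whose nucleophilic carbon (the former α-CH2) adds to the terminal carbon of 5; hydrolysis of the resulting iminium returns the amine and keto aldehyde 7, and under TsOH the enol of the methyl ketone attacks the formyl carbon to give aldol 8, which dehydrates to the conjugated enone 9. The closest known chemistry is the secondary-amine-catalysed Michael addition of aldehydes to vinyl ketones followed by acid-mediated aldol cyclodehydration, an enamine variant of the Robinson annulation long used for 4-alkylcyclohex-2-enones. The single ring closes in a 6-(enolendo)-exo-trig aldol mode that, after loss of water, leaves the C2=C3 double bond, the Michael step having already made the C1–C6 single bond. The new stereocentre at ring C1 is set without control (achiral amine, racemate), which is acceptable because this carbon becomes an aromatic sp2 centre in step 4. The step needs mono-alkylation at the aldehyde α-carbon and six-ring aldol regiochemistry: 4 has a single enolisable position, the α-branched adduct 7 forms an enamine much more slowly so a second Michael addition is disfavoured, and the excess of 5 should keep the cross-addition ahead of aldehyde self-aldol. Of the enol/carbonyl pairings open to 7 only methyl-onto-formyl gives an unstrained ring (the others would close four-membered rings), and the acyloxy group sits γ to the formyl carbon and cannot β-eliminate, so the ester should pass through unchanged.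

Step 4
Reactants: 9 racemic 2-(4-oxocyclohex-2-en-1-yl)ethyl hexacosanoate
Product: 11 2-(4-hydroxyphenyl)ethyl hexacosanoate, via dienone 10 (not isolated)
Conditions: Pd(TFA)2 (5 mol %), 2-(dimethylamino)pyridine (10 mol %), TsOH·H2O (20 mol %), O2 (1 atm), DMSO, 80 °C
Reagents that add atoms: none
Why: Pd(II)-catalysed aerobic dehydrogenation of a cyclohexenone, in which α-palladation at C5 and β-hydride elimination towards C6 give the cross-conjugated dienone 10, which tautomerises through its C1–H to the phenol while O2 reoxidises Pd(0); the former stereocentre disappears and the ester is inert.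

**Compound list**

1 | hexacosanoic acid | CCCCCCCCCCCCCCCCCCCCCCCCCC(=O)O | starting material
2 | butane-1,4-diol | OCCCCO | starting material
3 | 4-hydroxybutyl hexacosanoate | CCCCCCCCCCCCCCCCCCCCCCCCCC(=O)OCCCCO | intermediate
4 | 4-oxobutyl hexacosanoate | CCCCCCCCCCCCCCCCCCCCCCCCCC(=O)OCCCC=O | intermediate
5 | methyl vinyl ketone (but-3-en-2-one) | CC(=O)C=C | starting material
6 | (E)-4-(diethylamino)but-3-en-1-yl hexacosanoate (enamine, not isolated) | CCCCCCCCCCCCCCCCCCCCCCCCCC(=O)OCC/C=C/N(CC)CC | intermediate
7 | racemic 3-formyl-6-oxoheptyl hexacosanoate (keto aldehyde, not isolated) | CCCCCCCCCCCCCCCCCCCCCCCCCC(=O)OCCC(C=O)CCC(C)=O | intermediate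
8 | 2-(2-hydroxy-4-oxocyclohexyl)ethyl hexacosanoate (aldol, racemic mixture of diastereomers, not isolated) | CCCCCCCCCCCCCCCCCCCCCCCCCC(=O)OCCC1CCC(=O)CC1O | intermediate
9 | racemic 2-(4-oxocyclohex-2-en-1-yl)ethyl hexacosanoate (ring C1 bears the CH2CH2O arm, C2=C3, C4=O) | CCCCCCCCCCCCCCCCCCCCCCCCCC(=O)OCCC1CCC(=O)C=C1 | intermediate
10 | 2-(4-oxocyclohexa-2,5-dien-1-yl)ethyl hexacosanoate (achiral dienone, not isolated) | CCCCCCCCCCCCCCCCCCCCCCCCCC(=O)OCCC1C=CC(=O)C=C1 | intermediate
11 | 2-(4-hydroxyphenyl)ethyl hexacosanoate (achiral) | CCCCCCCCCCCCCCCCCCCCCCCCCC(=O)OCCc1ccc(O)cc1 | target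

**Count**

Total step count: 4. Longest linear sequence: 4 steps (1 → 3 → 4 → 9 → 11).

**Steps most likely to fail, with fallbacks**

Step 3. Self-aldol condensation of the unbranched aldehyde and amine-induced oligomerisation of the vinyl ketone may outrun the cross Michael addition, or a second Michael addition may follow the first. The fallback sets out from 4 and removes free aldehyde from the Michael stage. Compound 4 would be condensed with pyrrolidine (1.2 equiv, K2CO3, toluene, 0 °C to rt) to the isolated enamine (E)-4-(pyrrolidin-1-yl)but-3-en-1-yl hexacosanoate F1. Addition of 5 (toluene, rt, Stork enamine reaction) should give the cycloadduct-type Michael product 2-[6-methyl-2-(pyrrolidin-1-yl)-3,4-dihydro-2H-pyran-3-yl]ethyl hexacosanoate F2. Heating F2 with aqueous acetic acid/sodium acetate should hydrolyse it to keto aldehyde 7, where the fallback rejoins the route; 7 cyclodehydrates under the same acidic conditions through 8 to 9.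

Step 4. The aerobic palladium cycle may stall through precipitation of palladium black before conversion is complete, and the waxy substrate may dissolve poorly in DMSO. The fallback sets out from 9 and replaces direct C–H palladation by a pre-formed, regiodefined enol derivative. Soft enolisation (TMSOTf, Et3N, CH2Cl2, 0 °C) should give the cross-conjugated silyl dienol ether 2-[4-(trimethylsilyloxy)cyclohexa-2,4-dien-1-yl]ethyl hexacosanoate F3. Saegusa–Ito oxidation of F3 with Pd(OAc)2 (1 equiv, MeCN/THF, rt) should deliver dienone 10, where the fallback rejoins the route; 10 tautomerises to 11.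

Step 1. Over-acylation of the diol to the diester and rearrangement of the activated acid to an N-acylurea may erode the yield if the sparingly soluble acid couples slowly. The fallback sets out from 1 and makes the ester bond by O-alkylation with a masked aldehyde instead of acylating a diol. The caesium salt of 1 (Cs2CO3, DMF) would be alkylated with commercial 2-(3-chloropropyl)-1,3-dioxolane (NaI cat., 70 °C) to 3-(1,3-dioxolan-2-yl)propyl hexacosanoate F4. Mild acetal hydrolysis of F4 (80% aqueous AcOH, 50 °C) should give aldehyde 4, where the fallback rejoins the route, bypassing step 2 as well.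

**Further compounds**

F1 | step 3 | (E)-4-(pyrrolidin-1-yl)but-3-en-1-yl hexacosanoate | CCCCCCCCCCCCCCCCCCCCCCCCCC(=O)OCC/C=C/N1CCCC1
F2 | step 3 | 2-[6-methyl-2-(pyrrolidin-1-yl)-3,4-dihydro-2H-pyran-3-yl]ethyl hexacosanoate (racemic mixture of diastereomers) | CCCCCCCCCCCCCCCCCCCCCCCCCC(=O)OCCC1CC=C(C)OC1N2CCCC2
F3 | step 4 | racemic 2-[4-(trimethylsilyloxy)cyclohexa-2,4-dien-1-yl]ethyl hexacosanoate | CCCCCCCCCCCCCCCCCCCCCCCCCC(=O)OCCC1CC=C(O[Si](C)(C)C)C=C1
F4 | step 1 | 3-(1,3-dioxolan-2-yl)propyl hexacosanoate | CCCCCCCCCCCCCCCCCCCCCCCCCC(=O)OCCCC1OCCO1
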